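## Retrosynthetic overview

1. Botcinin K ⇐ Horner–Wadsworth–Emmons olefination (hexanal) of a C7 phosphonoacetate; C2/C3 ⇐ syn-hydrogenation of a 2-methyl β-keto-lactone enol.
2. Lactone ring (formed last) ⇐ intramolecular Claisen of an acetyl enolate onto a C5 methyl carbonate, which comes from an enantioselective, strain-releasing methanolysis of a meso cyclic carbonate (the symmetry-breaking step).
3. meso 2,6-diacetyl oxane ⇐ ethenolysis and Wacker oxidation of a meso 8-oxabicyclo[3.2.1]oct-6-ene; O-5/O-7 and 6-Me ⇐ double allylic oxidation and face-selective hydrogenation of a 3-methylidene group.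
4. Oxabicycle (first ring system; its oxane ring becomes the pyran of the target) ⇐ dearomative (4+3) cycloaddition of 2,5-dimethylfuran with the oxyallyl cation from tetrabromoacetone, setting both methyl-bearing ether carbons at once.
5. Ring order: oxabicycle → monocyclic oxane → δ-lactone.

Numbering used in names (botcinin numbering): C1 lactone C=O, C2, C3, C4 and C8 the methyl-bearing ether carbons, C5 and C7 the oxygenated carbons, C6 between them, C9/C10 the acetyl group. Target: (2R,3S,4R,5S,6S,7R,8R). In the oxabicycles, "exo" means on the side of the oxygen bridge and "endo" on the side of the C6=C7 bridge.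

The catalyst in step 8 is defined as the pseudo-enantiomer that leaves the carbonate on O-5 (giving 11).

## Route

Step 1
Reactants: 1 2,5-dimethylfuran; 2 1,1,3,3-tetrabromoacetone
Product: 4 meso-1,5-dimethyl-8-oxabicyclo[3.2.1]oct-6-en-3-one, via dibromo cycloadduct 3 (not isolated)
Conditions: Zn–Cu couple, THF, −10 °C → rt; then Zn–Cu couple, NH4Cl, MeOH, rt
Reagents that add atoms: none
Why: Noyori–Hoffmann dearomative (4+3) cycloaddition of the zinc oxyallyl cation (from reductive debromination of 2) across C2/C5 of the furan, followed by reductive removal of the two α-bromines; the suprafacial addition forces the two new tetrasubstituted ether carbons (C4 and C8 of the target) to be cis, giving a meso bicycle.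

Step 2
Reactants: 4 meso-1,5-dimethyl-8-oxabicyclo[3.2.1]oct-6-en-3-one
Product: 5 meso-1,5-dimethyl-3-methylidene-8-oxabicyclo[3.2.1]oct-6-ene
Conditions: MePPh3Br, KOtBu, THF, 0 → 50 °C
Reagents that add atoms: methyltriphenylphosphonium bromide C[P+](c1ccccc1)(c1ccccc1)c1ccccc1.[Br-]
Why: Wittig methylenation of an unhindered ketone flanked by two CH2 groups introduces the future 6-methyl carbon; no stereocentre is formed.

Step 3
Reactants: 5 meso-1,5-dimethyl-3-methylidene-8-oxabicyclo[3.2.1]oct-6-ene
Product: 6 meso-1,5-dimethyl-3-methylidene-8-oxabicyclo[3.2.1]oct-6-ene-2-exo,4-exo-diol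
Conditions: SeO2 (0.5 equiv), t-BuOOH (5 equiv), CH2Cl2, rt
Reagents that add atoms: tert-butyl hydroperoxide CC(C)(C)OO
Why: twofold SeO2 allylic oxidation (ene reaction, then 2,3-sigmatropic shift) at the only allylic C–H positions; oxygen is delivered to the open exo face (the endo face is covered by the C6=C7 bridge) so both hydroxyls end up axial and cis to the bridgehead methyls (C5 and C7 of the target), and the remaining carbinol C–H is equatorial and poorly aligned for over-oxidation to the enone.

Step 4
Reactants: 6 meso-1,5-dimethyl-3-methylidene-8-oxabicyclo[3.2.1]oct-6-ene-2-exo,4-exo-diol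
Product: 7 meso cyclic 2-exo,4-exo-carbonate of diol 6
Conditions: 1,1'-carbonyldiimidazole, DMAP (cat.), CH2Cl2, rt → 40 °C
Reagents that add atoms: 1,1'-carbonyldiimidazole O=C(n1ccnc1)n1ccnc1
Why: the syn-diaxial 1,3-diol closes readily to a six-membered cyclic carbonate (acyl substitution); its carbon becomes lactone C1 and the ring later locks the oxane conformation.

Step 5
Reactants: 7 meso cyclic 2-exo,4-exo-carbonate of diol 6
Product: 8 meso-2,6-diethenyl-2,6-dimethyl-4-methylideneoxane-3,5-diyl carbonate (vinyl groups cis to each other and trans to the carbonate oxygens)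
Conditions: ethylene (8 bar), second-generation Hoveyda–Grubbs catalyst RuCl2(H2IMes)(=CH-C6H4-2-OiPr) (5 mol%), toluene, 60 °C; ethyl vinyl ether quench before venting
Reagents that add atoms: ethylene C=C
Why: strain-driven ring-opening metathesis with ethylene (ethenolysis) of the bicyclic cis-alkene by the small ruthenium methylidene; the 1,1-disubstituted exocyclic alkene is inert, and the stereocentres are untouched.

Step 6
Reactants: 8 meso-2,6-diethenyl-2,6-dimethyl-4-methylideneoxane-3,5-diyl carbonate
Product: 9 meso-2,6-diacetyl-2,6-dimethyl-4-methylideneoxane-3,5-diyl carbonate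
Conditions: PdCl2(quinox) (5 mol%; quinox = 2-(4,5-dihydro-1,3-oxazol-2-yl)quinoline), AgSbF6 (12 mol%), aq. t-BuOOH, CH2Cl2, 0 °C → rt
Reagents that add atoms: tert-butyl hydroperoxide CC(C)(C)OO
Why: twofold Wacker-type oxidation under Sigman's conditions, which give the methyl ketone (Markovnikov) even next to an oxygen-bearing carbon; the 1,1-disubstituted alkene cannot give a ketone and cannot isomerise into the ring (bridgehead position of the carbonate bicycle).

Step 7
Reactants: 9 meso-2,6-diacetyl-2,6-dimethyl-4-methylideneoxane-3,5-diyl carbonate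
Product: 10 meso-2,6-diacetyl-2,4,6-trimethyloxane-3,5-diyl carbonate (4-methyl cis to the two acetyl groups)
Conditions: H2 (4 bar), 5% Rh/Al2O3, EtOAc, rt
Reagents that add atoms: none
Why: heterogeneous syn-hydrogenation; the carbonate holds the oxane with both acetyl groups axial so that they cover one face of the alkene, hydrogen enters from the open face next to the carbonate oxygens, and the methyl is pushed to the acetyl face (the C6 configuration of the target); rhodium is chosen over palladium to avoid allylic C–O hydrogenolysis and ketone reduction.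

Step 8
Reactants: 10 meso-2,6-diacetyl-2,4,6-trimethyloxane-3,5-diyl carbonate
Product: 11 (2S,3S,4R,5R,6R)-2,6-diacetyl-5-hydroxy-2,4,6-trimethyloxan-3-yl methyl carbonate (carbonate on O-5 and free 7-OH in botcinin numbering)
Conditions: MeOH (10 equiv), quinidine- or quinine-derived 3,5-bis(trifluoromethyl)phenyl squaramide organocatalyst (10 mol%, the pseudo-enantiomer that gives 11), MTBE, −20 °C
Reagents that add atoms: methanol CO
Why: Proposed new method: the bifunctional cinchona squaramide should hydrogen-bond the unhindered carbonate C=O, deliver methanol by general-base catalysis and then protonate one of the two enantiotopic ring oxygens as the tetrahedral intermediate collapses; the opening is irreversible because it releases the syn-axial acetyl/methyl/acetyl strain and the ring flips to the all-equatorial chair, in which the freed 7-OH cannot reach the carbonate (no migration, no racemisation); the closest known reaction type is the cinchona-alkaloid-catalysed enantioselective alcoholysis of meso cyclic anhydrides; no new stereocentre forms, but the choice between O-5 and O-7 fixes the absolute configuration of all five ring stereocentres.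

Step 9
Reactants: 11 (2S,3S,4R,5R,6R)-2,6-diacetyl-5-hydroxy-2,4,6-trimethyloxan-3-yl methyl carbonate
Product: 13 2-methyl β-keto lactone (7-hydroxy-2-methyl-3-oxo botcinin core; enol form drawn), via unmethylated keto lactone enolate 12 (not isolated)
Conditions: LiN(SiMe3)2 (3.0 equiv), THF, −78 → −30 °C; then MeI (1.05 equiv), DMPU, −30 → 0 °C; aq. NH4Cl
Reagents that add atoms: iodomethane CI
Why: intramolecular Claisen (Dieckmann-type) condensation, in which only the enolate of the C4 acetyl can reach the equatorial C5 carbonate (six-membered, trans-fused ring, methoxide leaves), followed by C-methylation of the resulting β-keto-lactone enolate with a soft electrophile; C2 stays enolisable here and is set in step 11.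

Step 10
Reactants: 13 2-methyl β-keto lactone; 14 (diethoxyphosphoryl)acetic acid
Product: 15 7-O-(diethoxyphosphoryl)acetyl-2-methyl β-keto lactone (enol form drawn)
Conditions: DCC, DMAP (cat.), CH2Cl2, 0 °C → rt
Reagents that add atoms: none
Why: Steglich esterification of the only alcohol; any enol ester formed at O-3 is itself an acyl donor and is funnelled by DMAP to the more stable alkyl ester, and C-acylation at the already methylated C2 would give a non-enolisable triketone and is disfavoured.

Step 11
Reactants: 15 7-O-(diethoxyphosphoryl)acetyl-2-methyl β-keto lactone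
Product: 16 (2R,3S,4R,5S,6S,7R,8R)-7-O-(diethoxyphosphoryl)acetyl-3-hydroxy botcinin core
Conditions: H2 (60 bar), 5% Rh/Al2O3, EtOAc, rt
Reagents that add atoms: none
Why: heterogeneous syn-hydrogenation of the enol C2=C3 (as in the reduction of tetronic acids and of the orlistat dihydropyranone) from the face opposite the axial 4-methyl, placing 2-Me and 3-OH cis to 4-Me and setting C2 (the less stable epimer, obtained kinetically) and C3 in one step; the saturated phosphonoacetate survives, and the neopentyl-type C9 methyl ketone is expected to be reduced much more slowly.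

Step 12
Reactants: 16 (2R,3S,4R,5S,6S,7R,8R)-7-O-(diethoxyphosphoryl)acetyl-3-hydroxy botcinin core; 17 hexanal
Product: 18 Botcinin K
Conditions: LiCl, i-Pr2NEt, MeCN, 0 °C → rt (17, 3 equiv)
Reagents that add atoms: none
Why: Horner–Wadsworth–Emmons olefination under Masamune–Roush conditions gives the (E)-oct-2-enoate; the base is too weak to epimerise C2, and excess aldehyde outruns intramolecular attack on the hindered C9 ketone.

## Compound list

1 | 2,5-dimethylfuran | Cc1ccc(C)o1 | starting material
2 | 1,1,3,3-tetrabromoacetone | O=C(C(Br)Br)C(Br)Br | starting material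
3 | 2,4-dibromo-1,5-dimethyl-8-oxabicyclo[3.2.1]oct-6-en-3-one (mixture of bromo epimers, cis bridgeheads) | O=C1C(Br)[C@@]2(C)C=C[C@@](C)(C1Br)O2 | intermediate
4 | meso-1,5-dimethyl-8-oxabicyclo[3.2.1]oct-6-en-3-one | O=C1C[C@@]2(C)C=C[C@@](C)(C1)O2 | intermediate
5 | meso-1,5-dimethyl-3-methylidene-8-oxabicyclo[3.2.1]oct-6-ene | C=C1C[C@@]2(C)C=C[C@@](C)(C1)O2 | intermediate
6 | meso-1,5-dimethyl-3-methylidene-8-oxabicyclo[3.2.1]oct-6-ene-2-exo,4-exo-diol | O[C@@H]1C(=C)[C@H](O)[C@@]2(C)C=C[C@]1(C)O2 | intermediate
7 | meso cyclic 2-exo,4-exo-carbonate of 6 | O=C1O[C@@H]2C(=C)[C@H](O1)[C@@]3(C)C=C[C@]2(C)O3 | intermediate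
8 | meso-2,6-diethenyl-2,6-dimethyl-4-methylideneoxane-3,5-diyl carbonate | O=C1O[C@@H]2C(=C)[C@H](O1)[C@@](C)(C=C)O[C@@]2(C)C=C | intermediate
9 | meso-2,6-diacetyl-2,6-dimethyl-4-methylideneoxane-3,5-diyl carbonate | O=C1O[C@@H]2C(=C)[C@H](O1)[C@@](C)(C(C)=O)O[C@@]2(C)C(C)=O | intermediate
10 | meso-2,6-diacetyl-2,4,6-trimethyloxane-3,5-diyl carbonate (4-Me cis to the acetyl groups) | O=C1O[C@@H]2[C@@H](C)[C@H](O1)[C@@](C)(C(C)=O)O[C@@]2(C)C(C)=O | intermediate
11 | (2S,3S,4R,5R,6R)-2,6-diacetyl-5-hydroxy-2,4,6-trimethyloxan-3-yl methyl carbonate | O[C@@H]1[C@@H](C)[C@H](OC(=O)OC)[C@@](C)(C(C)=O)O[C@@]1(C)C(C)=O | intermediate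
12 | unmethylated keto lactone (7-hydroxy-3-oxo botcinin core, ring stereocentres as in 18; formed as its lithium enolate, neutral form drawn) | O[C@@H]1[C@@H](C)[C@@H]2OC(=O)CC(=O)[C@@]2(C)O[C@@]1(C)C(C)=O | intermediate
13 | 2-methyl β-keto lactone (7-hydroxy-2-methyl-3-oxo botcinin core, ring stereocentres as in 18; enol tautomer drawn) | O[C@@H]1[C@@H](C)[C@@H]2OC(=O)C(C)=C(O)[C@@]2(C)O[C@@]1(C)C(C)=O | intermediate
14 | (diethoxyphosphoryl)acetic acid | CCOP(=O)(OCC)CC(=O)O | starting material
15 | 7-O-(diethoxyphosphoryl)acetyl-2-methyl β-keto lactone (enol tautomer drawn) | CCOP(=O)(OCC)CC(=O)O[C@@H]1[C@@H](C)[C@@H]2OC(=O)C(C)=C(O)[C@@]2(C)O[C@@]1(C)C(C)=O | intermediate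
16 | (2R,3S,4R,5S,6S,7R,8R)-7-O-(diethoxyphosphoryl)acetyl-3-hydroxy botcinin core | CCOP(=O)(OCC)CC(=O)O[C@@H]1[C@@H](C)[C@@H]2OC(=O)[C@H](C)[C@H](O)[C@@]2(C)O[C@@]1(C)C(C)=O | intermediate
17 | hexanal | CCCCCC=O | starting material
18 | Botcinin K | CCCCC/C=C/C(=O)O[C@@H]1[C@@H](C)[C@@H]2OC(=O)[C@H](C)[C@H](O)[C@@]2(C)O[C@@]1(C)C(C)=O | target

## Step count and risks

Total step count: 12. Longest linear sequence: 12 steps (from 1 and 2 to 18); the route is fully linear and uses no protecting groups.

The three steps most likely to fail: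

Step 8 (enantioselective methanolysis of the meso carbonate) is unprecedented for cyclic carbonates and may give low enantioselectivity. The fallback sets out from 10 and comes back at 13. Compound 10 is opened with the stoichiometric chiral nucleophile (S)-1-phenylethanol (DBU cat., THF, 0 °C) to give two diastereomeric mixed carbonates: the O-5 (S)-1-phenylethyl carbonate F7 and the O-7 (S)-1-phenylethyl carbonate F8. These are separated by chromatography. F7 is then put through the conditions of step 9, with 1-phenylethoxide as the leaving group in the Claisen closure, to give 13.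

Step 5 (ethenolysis) may stall because the alkene sits between two quaternary carbons. The fallback sets out from 7 and comes back at 10. The exocyclic alkene of 7 is first reduced by hydrogen-atom-transfer hydrogenation (Mn(dpm)3, dpm = dipivaloylmethanate, PhSiH3, t-BuOOH, i-PrOH), with hydrogen delivered from the exo face, to give the 3-endo-methyl bicyclic carbonate F4. Ozonolysis (O3, CH2Cl2, −78 °C; Me2S) then cleaves the bicyclic alkene regardless of hindrance to the meso dialdehyde F5. Twofold Wittig methylenation (Ph3P=CH2, THF, −78 → 0 °C) gives the meso divinyl carbonate F6, and the Wacker oxidation of step 6 converts F6 directly into 10.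

Step 3 (double allylic oxidation) may stop at the mono-alcohol or over-oxidise. The fallback sets out from 4 and comes back at 7; the oxygens are introduced by enolate oxidation before the methylidene group is made. Ketone 4 is hydroxylated from the exo face (KN(SiMe3)2, Davis oxaziridine, THF, −78 °C) to the racemic 2-exo-hydroxy ketone F1. A second round (2.2 equiv KN(SiMe3)2, Davis oxaziridine) gives the meso 2-exo,4-exo-dihydroxy ketone F2. 1,1'-Carbonyldiimidazole closes it to the meso carbonate ketone F3. Wittig methylenation of the ketone, which is far more electrophilic than the carbonate (Ph3P=CH2, THF, −78 → 0 °C), gives 7.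

Further compounds
F1 | step 3 | racemic 2-exo-hydroxy-1,5-dimethyl-8-oxabicyclo[3.2.1]oct-6-en-3-one (one enantiomer drawn) | O[C@@H]1C(=O)C[C@@]2(C)C=C[C@]1(C)O2
F2 | step 3 | meso-2-exo,4-exo-dihydroxy-1,5-dimethyl-8-oxabicyclo[3.2.1]oct-6-en-3-one | O[C@@H]1C(=O)[C@H](O)[C@@]2(C)C=C[C@]1(C)O2
F3 | step 3 | meso cyclic 2-exo,4-exo-carbonate of F2 | O=C1O[C@@H]2C(=O)[C@H](O1)[C@@]3(C)C=C[C@]2(C)O3
F4 | step 5 | meso cyclic 2-exo,4-exo-carbonate of 1,3-endo,5-trimethyl-8-oxabicyclo[3.2.1]oct-6-ene-2,4-diol | O=C1O[C@@H]2[C@@H](C)[C@H](O1)[C@@]3(C)C=C[C@]2(C)O3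
F5 | step 5 | meso-2,6-diformyl-2,4,6-trimethyloxane-3,5-diyl carbonate | O=C1O[C@@H]2[C@@H](C)[C@H](O1)[C@@](C)(C=O)O[C@@]2(C)C=O
F6 | step 5 | meso-2,6-diethenyl-2,4,6-trimethyloxane-3,5-diyl carbonate | O=C1O[C@@H]2[C@@H](C)[C@H](O1)[C@@](C)(C=C)O[C@@]2(C)C=C
F7 | step 8 | O-5 (S)-1-phenylethyl carbonate of the 2,6-diacetyl-2,4,6-trimethyloxane-3,5-diol (free 7-OH) | O[C@@H]1[C@@H](C)[C@H](OC(=O)O[C@@H](C)c2ccccc2)[C@@](C)(C(C)=O)O[C@@]1(C)C(C)=O
F8 | step 8 | O-7 (S)-1-phenylethyl carbonate of the 2,6-diacetyl-2,4,6-trimethyloxane-3,5-diol (free 5-OH) | C[C@H](OC(=O)O[C@@H]1[C@@H](C)[C@H](O)[C@@](C)(C(C)=O)O[C@@]1(C)C(C)=O)c1ccccc1
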